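**Plan** (isoflavan numbering: O1, C2, C3, C4, C4a, C5–C8, C8a; ring B primed)
- Retrosynthesis: the two MOM ethers on ring B are put back. Ring C is then cut at O1–C2 and C4–C4a in one stroke. Last, C3–C1′ and C3′–prenyl are cut.
- The double cut gives two achiral halves. One is 2,6-dihydroxy-4-methoxybenzaldehyde (ring A). The other is a 3-aryloxetane holding ring B and C2–C3–C4, with a temporary oxygen bridge from C2 to C4.
- Enabling feature: C3 bears two CH2 groups (C2, C4) and is stereogenic only because one ends on O1 and the other on C4a. C1′ lies para to O4′ and ortho to O2′, so ring B can assist C–O ionisation as a phenonium ion. Ring A is C2v-symmetric, so its two OH/ortho-CH pairs are one and the same 1,3-bis-nucleophile.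
- Forward: resorcinol becomes ring B by two directed lithiations (prenyl at C3′, oxetane at C1′). Phloroglucinaldehyde becomes ring A by one methylation. The halves are joined and ring C, the only ring made, closes in step 5. MOM removal ends the route.
- Stereochemistry: the single stereocentre C3 (R) comes from catalyst-controlled desymmetrisation of the prochiral oxetane in step 5 and is not touched afterwards.

Key step: step 5

Assumption: the sense of induction of the chiral acid in step 5 cannot be derived from precedent. The enantiomer used is the one found in a test run to lead to the (3R) series.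

Step 1
Reactants: 1 resorcinol (benzene-1,3-diol)
Product: 2 1,3-bis(methoxymethoxy)benzene
Conditions: NaH, MOMCl, DMF, 0 °C → rt
Reagents that add atoms: chloromethyl methyl ether (MOMCl), COCCl
Why: Williamson-type O-alkylation of the bis-phenoxide; the MOM ethers protect both phenols and later direct both lithiations.

Step 2
Reactants: 2 1,3-bis(methoxymethoxy)benzene
Product: 4 1,3-bis(methoxymethoxy)-2-(3-methylbut-2-en-1-yl)benzene, via 2-lithio arene 3 (not isolated)
Conditions: n-BuLi, THF, 0 °C → rt; prenyl bromide, −78 °C → rt
Reagents that add atoms: prenyl bromide (1-bromo-3-methylbut-2-ene), CC(C)=CCBr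
Why: Directed ortho-metalation removes the C–H between the two chelating OMOM groups, and SN2 alkylation of the aryllithium at the primary carbon of prenyl bromide places the prenyl group between the two oxygens.

Step 3
Reactants: 4 1,3-bis(methoxymethoxy)-2-(3-methylbut-2-en-1-yl)benzene; 5 3-iodooxetane
Product: 8 3-[2,4-bis(methoxymethoxy)-3-(3-methylbut-2-en-1-yl)phenyl]oxetane, via 4-lithio arene 6 (not isolated), via aryl Grignard reagent 7 (not isolated)
Conditions: n-BuLi, TMEDA, THF, 0 °C; MgBr2·OEt2; then 5, CoCl2 (5 mol %), trans-N,N,N′,N′-tetramethylcyclohexane-1,2-diamine (6 mol %), THF, 0 °C → rt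
Reagents that add atoms: none
Why: A second directed ortho-metalation takes one of the two equivalent C–H bonds next to an OMOM group, and after transmetalation the aryl Grignard reagent couples with the secondary iodide in a cobalt-catalysed Kumada-type alkyl–aryl cross-coupling that runs through the oxetan-3-yl radical and leaves the strained ether intact.

Step 4
Reactants: 9 2,4,6-trihydroxybenzaldehyde
Product: 10 2,6-dihydroxy-4-methoxybenzaldehyde
Conditions: MeI (1.0 equiv), K2CO3 (1.0 equiv), acetone, rt
Reagents that add atoms: iodomethane, CI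
Why: Chemoselective Williamson O-methylation; the 4-OH is the only hydroxyl that cannot hydrogen-bond to the formyl group and, being para to it, is the most acidic, so one equivalent of base and MeI should alkylate it first and keep the C2v symmetry.

Step 5
Reactants: 8 3-[2,4-bis(methoxymethoxy)-3-(3-methylbut-2-en-1-yl)phenyl]oxetane; 10 2,6-dihydroxy-4-methoxybenzaldehyde
Product: 12 (3R)-3-[2,4-bis(methoxymethoxy)-3-(3-methylbut-2-en-1-yl)phenyl]-7-hydroxy-5-methoxy-3,4-dihydro-2H-chromene-8-carbaldehyde, via seco alcohol 11 (not isolated)
Conditions: 3,3′-bis(2,4,6-triisopropylphenyl)-1,1′-binaphthalene-2,2′-diyl N-(trifluoromethylsulfonyl)phosphoramidate (10 mol %, enantiomer chosen for the 3R configuration of 12), 10 (1.5 equiv), PhMe/CH2Cl2, 5 Å MS, rt; then, same flask, THF, PPh3, DIAD, 0 °C → rt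
Reagents that add atoms: none
Why: Proposed new method: the chiral acid protonates the oxetane oxygen of 8 in its pocket, C1′ of the electron-rich ring B pushes out one of the two enantiotopic CH2–O bonds to give a phenonium (spirocyclopropane) ion pair, and release of the ring strain lets C3 of aldehyde 10, the carbon ortho/para to three oxygen donors, open the three-membered ring at its CH2 in a Friedel–Crafts alkylation (C4–C4a) to give 11; PPh3/DIAD then convert the freed primary alcohol into an alkoxyphosphonium ion that the neighbouring phenol OH displaces (O1–C2). The closest known reaction types are the chiral-phosphoric-acid-catalysed desymmetrising opening of 3-aryloxetanes by sulfur, chloride and oxygen nucleophiles, the Friedel–Crafts capture of phenonium ions by electron-rich arenes, and the Mitsunobu closure of 2-(3-hydroxypropyl)phenols to chromans. The only ring closed, dihydropyran ring C, forms by 6-exo-tet SN2 attack of the phenol oxygen on C2. The only stereocentre, C3, is never a reacting atom: its configuration is fixed by which enantiotopic CH2 of the oxetane the catalyst hands to carbon, so it is catalyst-controlled, and it has no pathway for epimerisation afterwards. The step needs C- over O-alkylation and a single site on ring A: the OH groups of 10 are engaged in hydrogen bonds to the formyl group and to the catalyst anion, the C2v symmetry of 10 makes its two O/C pairs identical with the formyl carbon blocking the position between the hydroxyls, and an O-alkylated by-product cannot close to a chroman under Mitsunobu conditions, so it should cost material but not enantiopurity.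

Step 6
Reactants: 12 (3R)-3-[2,4-bis(methoxymethoxy)-3-(3-methylbut-2-en-1-yl)phenyl]-7-hydroxy-5-methoxy-3,4-dihydro-2H-chromene-8-carbaldehyde
Product: 13 (3R)-3-[2,4-dihydroxy-3-(3-methylbut-2-en-1-yl)phenyl]-7-hydroxy-5-methoxy-3,4-dihydro-2H-chromene-8-carbaldehyde (target)
Conditions: HCl (cat.), MeOH, 40 °C
Reagents that add atoms: none
Why: Acid-catalysed acetal exchange (MOM cleavage) with methanol as formaldehyde acceptor, a standard unmasking of ortho-prenylated phenols; the mild acid is meant to spare the prenyl group and the aldehyde, and C3 is not affected.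

**Compound list**
1 | resorcinol (benzene-1,3-diol) | Oc1cccc(O)c1 | starting material
2 | 1,3-bis(methoxymethoxy)benzene | COCOc1cccc(OCOC)c1 | intermediate
3 | [2,6-bis(methoxymethoxy)phenyl]lithium | COCOc1cccc(OCOC)c1[Li] | intermediate
4 | 1,3-bis(methoxymethoxy)-2-(3-methylbut-2-en-1-yl)benzene | COCOc1cccc(OCOC)c1CC=C(C)C | intermediate
5 | 3-iodooxetane | IC1COC1 | starting material
6 | [2,4-bis(methoxymethoxy)-3-(3-methylbut-2-en-1-yl)phenyl]lithium | [Li]c1ccc(OCOC)c(CC=C(C)C)c1OCOC | intermediate
7 | [2,4-bis(methoxymethoxy)-3-(3-methylbut-2-en-1-yl)phenyl]magnesium bromide | Br[Mg]c1ccc(OCOC)c(CC=C(C)C)c1OCOC | intermediate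
8 | 3-[2,4-bis(methoxymethoxy)-3-(3-methylbut-2-en-1-yl)phenyl]oxetane | C1OCC1c1ccc(OCOC)c(CC=C(C)C)c1OCOC | intermediate
9 | 2,4,6-trihydroxybenzaldehyde | O=Cc1c(O)cc(O)cc1O | starting material
10 | 2,6-dihydroxy-4-methoxybenzaldehyde | COc1cc(O)c(C=O)c(O)c1 | intermediate
11 | 3-{(2R)-2-[2,4-bis(methoxymethoxy)-3-(3-methylbut-2-en-1-yl)phenyl]-3-hydroxypropyl}-2,6-dihydroxy-4-methoxybenzaldehyde | COc1cc(O)c(C=O)c(O)c1C[C@H](c1ccc(OCOC)c(CC=C(C)C)c1OCOC)CO | intermediate
12 | (3R)-3-[2,4-bis(methoxymethoxy)-3-(3-methylbut-2-en-1-yl)phenyl]-7-hydroxy-5-methoxy-3,4-dihydro-2H-chromene-8-carbaldehyde | COc1cc(O)c(C=O)c2c1C[C@H](c1ccc(OCOC)c(CC=C(C)C)c1OCOC)CO2 | intermediate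
13 | (3R)-3-[2,4-dihydroxy-3-(3-methylbut-2-en-1-yl)phenyl]-7-hydroxy-5-methoxy-3,4-dihydro-2H-chromene-8-carbaldehyde | COc1cc(O)c(C=O)c2c1C[C@H](c1ccc(O)c(CC=C(C)C)c1O)CO2 | target

Total step count: 6. Longest linear sequence: 5 (steps 1, 2, 3, 5, 6).

**Steps most likely to fail**

Step 5.
- The ring carbon of 10 may be too weak a nucleophile, so that the opening stalls.
- The 2′-OMOM oxygen may attack the activated oxetane first, closing a five-membered ring on ring B with MOM transfer.
- The phenonium ion may be opened at C3, which shifts the aryl group.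
- The catalyst may tell the two enantiotopic CH2 groups apart poorly.

The fallback sets out from 8 and 10 and returns at 12, using known chemistry only. Oxetane 8 is opened enantioselectively with chloride, using a chiral phosphoric acid and HCl released slowly from a chlorosilane on wet molecular sieves, to give the (R)-chlorohydrin F1. Mitsunobu etherification of its alcohol with an excess of 10 gives the chloroalkyl aryl ether F2 and so fixes O1–C2 at the carbinol carbon. Finkelstein exchange (NaI, acetone) gives the iodoalkyl aryl ether F3. K2CO3 in dilute DMF then closes C4–C4a by intramolecular C-alkylation of the 7-phenolate at its para carbon (Ar2-6 participation). C3 is not touched in any of these operations.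

Step 3. Deprotonation at the benzylic, allylic CH2 of the prenyl group may compete with ring lithiation. The ortho-substituted Grignard reagent may couple slowly, so that homocoupling and reduction of the iodide take over.

The fallback sets out from 4 (through aryllithium 6) and returns at 8. It builds the oxetane ring instead of coupling it.
- Quenching 6 with I2 gives the aryl iodide F4.
- CuI-catalysed arylation of diethyl malonate (Cs2CO3) gives the aryl malonate F5.
- LiAlH4 reduction gives the 2-arylpropane-1,3-diol F6.
- n-BuLi/TsCl gives the monotosylate F7, and a second equivalent of n-BuLi closes it to 8 by Williamson etherification.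

Step 4. Methylation may run on to the dimethyl ether or start at a chelated hydroxyl, which breaks the symmetry on which step 5 relies.

The fallback sets out from 9 and returns at 10. It reverses the logic. Exhaustive methylation (excess MeI, K2CO3) gives 2,4,6-trimethoxybenzaldehyde F8. AlCl3 in CH2Cl2 then removes only the two methyl groups ortho to the formyl group by chelation-controlled ether cleavage.

**Further compounds**
F1 | step 5 | (R)-chlorohydrin, (2R)-2-[2,4-bis(methoxymethoxy)-3-(3-methylbut-2-en-1-yl)phenyl]-3-chloropropan-1-ol | ClC[C@H](c1ccc(OCOC)c(CC=C(C)C)c1OCOC)CO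
F2 | step 5 | chloroalkyl aryl ether, 2-{(2R)-2-[2,4-bis(methoxymethoxy)-3-(3-methylbut-2-en-1-yl)phenyl]-3-chloropropoxy}-6-hydroxy-4-methoxybenzaldehyde | ClC[C@H](c1ccc(OCOC)c(CC=C(C)C)c1OCOC)COc1cc(OC)cc(O)c1C=O
F3 | step 5 | iodoalkyl aryl ether, 2-{(2R)-2-[2,4-bis(methoxymethoxy)-3-(3-methylbut-2-en-1-yl)phenyl]-3-iodopropoxy}-6-hydroxy-4-methoxybenzaldehyde | IC[C@H](c1ccc(OCOC)c(CC=C(C)C)c1OCOC)COc1cc(OC)cc(O)c1C=O
F4 | step 3 | aryl iodide, 1-iodo-2,4-bis(methoxymethoxy)-3-(3-methylbut-2-en-1-yl)benzene | Ic1ccc(OCOC)c(CC=C(C)C)c1OCOC
F5 | step 3 | aryl malonate, diethyl 2-[2,4-bis(methoxymethoxy)-3-(3-methylbut-2-en-1-yl)phenyl]propanedioate | CCOC(=O)C(C(=O)OCC)c1ccc(OCOC)c(CC=C(C)C)c1OCOC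
F6 | step 3 | 2-[2,4-bis(methoxymethoxy)-3-(3-methylbut-2-en-1-yl)phenyl]propane-1,3-diol | OCC(CO)c1ccc(OCOC)c(CC=C(C)C)c1OCOC
F7 | step 3 | monotosylate (racemic), 2-[2,4-bis(methoxymethoxy)-3-(3-methylbut-2-en-1-yl)phenyl]-3-hydroxypropyl 4-methylbenzenesulfonate | OCC(COS(=O)(=O)c1ccc(C)cc1)c1ccc(OCOC)c(CC=C(C)C)c1OCOC
F8 | step 4 | 2,4,6-trimethoxybenzaldehyde | COc1cc(OC)c(C=O)c(OC)c1
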